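**Plan**

1. Atom numbers follow carotenoid usage: C1 gem-dimethyl carbon, C3 carbinol, C5/C6 epoxide carbons, C7 methylene, C8 ketone, chain C9 to C12'. The retrosynthesis cuts, in this order, the C8–C9 bond (aldehyde plus alkenyl iodide), the C11=C12 alkene (phosphonate plus C10 dialdehyde), the two epoxide C–O bonds, and last the ring bonds C1–C2 and C5–C6 in one stroke.
2. The enabling feature is the 1,3-oxygen pattern of ring carbons C3 and C5 together with the gem-dimethyl carbon C1 next to C6. C2–C3–C4–C5 is a latent 1,4-zwitterion stored in a 3-methoxy-3-methylcyclobutanone, and C1=C6 is a trisubstituted alkene that ionises to a tertiary cation.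
3. Forward: the carbocycle is made first by this formal [4+2] annulation with an allyl group as the C7–C8 handle. The alkene is then moved to C5=C6, the epoxide is installed, and the pentaene is joined at C8–C9 near the end.
4. Stereochemistry: C3 comes from a ketoreductase reduction of a prochiral ketone. C5 and C6 come from hydroxyl-directed epoxidation cis to that carbinol, and a Mitsunobu inversion at C3 then gives the trans relation of the target. The all-E chain comes from an E-selective Horner–Wadsworth–Emmons step, a syn hydrozirconation and a stereoretentive coupling.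
5. The labile beta,gamma-epoxy ketone and the enal are unveiled together in the last step by MnO2 oxidation of the two allylic carbinols.

Key step: step 3

Remark: 5-methylhexa-1,4-diene, 1-bromobut-2-yne and (2E,4E,6E)-2,7-dimethylocta-2,4,6-trienedial are taken as purchasable. A ketoreductase of the required S selectivity is assumed to be found in a commercial screening panel. Cyclobutanone 5 is assumed to be isolable when kept free of acid, like its 3-ethoxy analogues.

**Route**

Step 1
Reactants: 1 2-methoxypropene; 2 dichloroacetyl chloride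
Product: 4 racemic 2,2-dichloro-3-methoxy-3-methylcyclobutan-1-one, via dichloroketene 3 (not isolated)
Conditions: Et3N, hexane, 0 °C to rt (1 in excess)
Reagents that add atoms: none
Why: Et3N dehydrochlorinates 2 to dichloroketene, which should add to the electron-rich enol ether in a ketene–alkene [2+2] cycloaddition, the nucleophilic CH2 terminus bonding to the ketene carbonyl carbon so that the methoxy-bearing carbon ends up beta to the ketone; the single stereocentre is racemic and vanishes in step 2.

Step 2
Reactants: 4 racemic 2,2-dichloro-3-methoxy-3-methylcyclobutan-1-one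
Product: 5 3-methoxy-3-methylcyclobutan-1-one
Conditions: Zn dust, NH4Cl, MeOH, 0 °C to rt
Reagents that add atoms: none
Why: Zinc should reduce both alpha C–Cl bonds through the zinc enolate (reductive dehalogenation of an alpha-halo ketone) under near-neutral conditions that spare the acid-labile tertiary beta-methoxy ketone; the product is achiral.

Step 3
Reactants: 5 3-methoxy-3-methylcyclobutan-1-one; 6 5-methylhexa-1,4-diene
Product: 8 racemic 3,5,5-trimethyl-4-(prop-2-en-1-yl)cyclohex-2-en-1-one, via methoxy ketone cycloadduct 7 (not isolated)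
Conditions: SnCl4 (20 mol%), 6 (3 equiv), CH2Cl2, −45 to 0 °C; then TsOH·H2O (10 mol%), rt
Reagents that add atoms: none
Why: Proposed new method: SnCl4 binds the ketone oxygen of 5 and the methoxy lone pair pushes open the strained ring bond between an alpha-CH2 and the methoxy-bearing carbon, giving a 1,4-zwitterion (tin enolate at C2/C3, oxocarbenium ion at C5); the CH carbon of the trisubstituted alkene of 6 attacks the oxocarbenium carbon (C5–C6 bond) in the Markovnikov sense, the tertiary cation so formed at the gem-dimethyl carbon C1 is captured by the enolate carbon (C1–C2 bond) to give 7, and the acid then expels methanol by beta-elimination to the conjugated enone 8. The closest known reaction type is the SnCl4-promoted formal [4+2] cycloaddition of 3-alkoxycyclobutanones with allylsilanes (intermolecular) and with tethered alkenes (intramolecular); an untethered, unactivated trisubstituted alkene is the untested element, and its nucleophilicity is of the same order as that of an allylsilane. The six-membered carbocycle closes stepwise, the second bond by 6-(enolendo) C-alkylation of the tin enolate by the tertiary carbocation. Two stereocentres arise in 7 (the methoxy-bearing C5 and the allyl-bearing C6) without control, and none is needed, because the elimination removes the first and step 4 removes the second, so 8 is carried on as the racemate. The step needs site selectivity for the trisubstituted over the terminal alkene of 6 and for its CH terminus, both secured by the stability of the tertiary cation flanked by two methyl groups, and it needs ring closure to outrun proton loss from that cation, which the tin enolate held in a six-membered array and the low temperature should secure; excess 6 counters collapse of the zwitterion to 4-methoxypent-3-en-2-one.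

Step 4
Reactants: 8 racemic 3,5,5-trimethyl-4-(prop-2-en-1-yl)cyclohex-2-en-1-one
Product: 10 3,5,5-trimethyl-4-(prop-2-en-1-yl)cyclohex-3-en-1-one, via potassium dienolate 9 (not isolated)
Conditions: KOtBu (3 equiv), t-BuOH, rt; then poured into cold 10% aq AcOH
Reagents that add atoms: none
Why: Excess KOtBu should convert the enone reversibly into the more substituted endocyclic dienolate (gamma-deprotonation at the allyl-bearing ring CH), and fast kinetic protonation at the alpha-carbon gives the beta,gamma-unsaturated ketone (deconjugative isomerisation of an enone), which erases the uncontrolled stereocentre and places the alkene at C5=C6.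

Step 5
Reactants: 10 3,5,5-trimethyl-4-(prop-2-en-1-yl)cyclohex-3-en-1-one
Product: 11 (1S)-3,5,5-trimethyl-4-(prop-2-en-1-yl)cyclohex-3-en-1-ol
Conditions: ketoreductase (S-selective), NADP+ (cat.), i-PrOH, phosphate buffer pH 7, DMSO (10 vol%), 30 °C
Reagents that add atoms: none
Why: Biocatalytic asymmetric ketone reduction: the enzyme pocket should tell the gem-dimethyl flank from the alkene flank and deliver hydride from NADPH (recycled by isopropanol) to one face, setting the carbinol centre as S at neutral pH, where the alkene should not move back into conjugation.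

Step 6
Reactants: 11 (1S)-3,5,5-trimethyl-4-(prop-2-en-1-yl)cyclohex-3-en-1-ol
Product: 12 (1R,3R,6S)-1,5,5-trimethyl-6-(prop-2-en-1-yl)-7-oxabicyclo[4.1.0]heptan-3-ol (hydroxyl cis to the epoxide oxygen)
Conditions: VO(acac)2 (5 mol%), t-BuOOH (anhydrous, 1.5 equiv), toluene, 0 °C to rt
Reagents that add atoms: tert-butyl hydroperoxide CC(C)(C)OO
Why: Hydroxyl-directed epoxidation: the homoallylic hydroxyl binds vanadium and the bound peroxide should deliver oxygen to the same face of the electron-rich tetrasubstituted ring alkene, setting both epoxide carbons cis to the carbinol oxygen and leaving the undirected terminal alkene untouched.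

Step 7
Reactants: 12 (1R,3R,6S)-1,5,5-trimethyl-6-(prop-2-en-1-yl)-7-oxabicyclo[4.1.0]heptan-3-ol
Product: 13 (1R,3S,6S)-1,5,5-trimethyl-6-(prop-2-en-1-yl)-7-oxabicyclo[4.1.0]heptan-3-yl benzoate (ester trans to the epoxide oxygen)
Conditions: PhCO2H, PPh3, DIAD, toluene, 0 °C to rt
Reagents that add atoms: benzoic acid OC(=O)c1ccccc1
Why: Mitsunobu reaction: the alcohol is activated as an alkoxyphosphonium ion and displaced by benzoate in an SN2 step with inversion, which should turn the cis epoxy alcohol into the trans ester required by the target and protects the carbinol for steps 8 and 13.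

Step 8
Reactants: 13 (1R,3S,6S)-1,5,5-trimethyl-6-(prop-2-en-1-yl)-7-oxabicyclo[4.1.0]heptan-3-yl benzoate
Product: 15 (1R,3S,6S)-1,5,5-trimethyl-6-(2-oxoethyl)-7-oxabicyclo[4.1.0]heptan-3-yl benzoate, via ozonide 14 (not isolated)
Conditions: O3, CH2Cl2, −78 °C; then Me2S, −78 °C to rt; used crude
Reagents that add atoms: ozone [O-][O+]=O
Why: Ozonolysis cleaves the only remaining alkene and reductive work-up should give the aldehyde, shorter by one carbon, without acid or base, as the beta,gamma-epoxy aldehyde demands; no stereocentre is touched.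

Step 9
Reactants: 16 1-bromobut-2-yne
Product: 17 diethyl but-2-yn-1-ylphosphonate
Conditions: P(OEt)3, neat, 120 °C, EtBr distilled off
Reagents that add atoms: triethyl phosphite CCOP(OCC)OCC
Why: Michaelis–Arbuzov reaction: the phosphite displaces the propargylic bromide and the bromide ion dealkylates the phosphonium salt.

Step 10
Reactants: 17 diethyl but-2-yn-1-ylphosphonate; 18 (2E,4E,6E)-2,7-dimethylocta-2,4,6-trienedial
Product: 20 (2E,4E,6E,8E)-2,7-dimethyldodeca-2,4,6,8-tetraen-10-ynal, via sodium phosphonate anion 19 (not isolated)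
Conditions: NaHMDS, THF, −78 °C; then added to 18 (3 equiv, excess recovered), −78 to 0 °C
Reagents that add atoms: none
Why: Horner–Wadsworth–Emmons olefination of one formyl group of the symmetrical dialdehyde by the propargylic phosphonate anion should give the new disubstituted alkene with E geometry, and the excess of dialdehyde limits double olefination.

Step 11
Reactants: 20 (2E,4E,6E,8E)-2,7-dimethyldodeca-2,4,6,8-tetraen-10-ynal
Product: 21 (2E,4E,6E,8E)-2,7-dimethyldodeca-2,4,6,8-tetraen-10-yn-1-ol
Conditions: NaBH4, MeOH/THF, 0 °C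
Reagents that add atoms: none
Why: Borohydride 1,2-reduction masks the conjugated aldehyde as the allylic alcohol, which is inert in the chromium coupling and is re-oxidised in the last step.

Step 12
Reactants: 21 (2E,4E,6E,8E)-2,7-dimethyldodeca-2,4,6,8-tetraen-10-yn-1-ol
Product: 23 (2E,4E,6E,8E,10E)-11-iodo-2,7-dimethyldodeca-2,4,6,8,10-pentaen-1-ol, via alkenylzirconocene chloride 22 (not isolated)
Conditions: Cp2Zr(H)Cl (2.5 equiv), THF, rt to 40 °C; then I2, THF, −20 °C
Reagents that add atoms: iodine [I][I]
Why: Hydrozirconation adds Zr–H syn across the alkyne (one further equivalent is consumed by the hydroxyl), the metal should settle with excess reagent on the less hindered methyl-bearing carbon, and iodinolysis proceeds with retention to give the E trisubstituted alkenyl iodide.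

Step 13
Reactants: 15 (1R,3S,6S)-1,5,5-trimethyl-6-(2-oxoethyl)-7-oxabicyclo[4.1.0]heptan-3-yl benzoate; 23 (2E,4E,6E,8E,10E)-11-iodo-2,7-dimethyldodeca-2,4,6,8,10-pentaen-1-ol
Product: 24 (1R,3S,6S)-6-[(3E,5E,7E,9E,11E)-2,13-dihydroxy-3,7,12-trimethyltrideca-3,5,7,9,11-pentaen-1-yl]-1,5,5-trimethyl-7-oxabicyclo[4.1.0]heptan-3-yl benzoate (both epimers at the new carbinol)
Conditions: CrCl2 (6 equiv), NiCl2 (2 mol%), degassed DMSO, rt, dark
Reagents that add atoms: none
Why: Nozaki–Hiyama–Kishi coupling: zerovalent nickel inserts into the C–I bond, the alkenyl group passes to trivalent chromium with retention of geometry and should add chemoselectively to the aldehyde under neutral conditions that tolerate the epoxide, the benzoate and the free hydroxyl; the new carbinol centre is not controlled and is removed in step 15.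

Step 14
Reactants: 24 the benzoate diol from step 13
Product: 25 (2E,4E,6E,8E,10E)-13-[(1S,4S,6R)-4-hydroxy-2,2,6-trimethyl-7-oxabicyclo[4.1.0]heptan-1-yl]-2,7,11-trimethyltrideca-2,4,6,8,10-pentaene-1,12-diol (both epimers at C12)
Conditions: K2CO3 (cat.), MeOH, rt
Reagents that add atoms: none
Why: Base-catalysed transesterification (methanolysis) should remove the benzoate before the base-sensitive beta,gamma-epoxy ketone exists; the tetrasubstituted epoxide and the polyene tolerate these conditions.

Step 15
Reactants: 25 the triol from step 14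
Product: 26 (2E,4E,6E,8E,10E)-13-[(1S,4S,6R)-4-hydroxy-2,2,6-trimethyl-7-oxabicyclo[4.1.0]heptan-1-yl]-2,7,11-trimethyl-12-oxotrideca-2,4,6,8,10-pentaenal (CNP0310604.1)
Conditions: MnO2 (activated, excess), CH2Cl2, rt, dark
Reagents that add atoms: none
Why: MnO2 should oxidise only the two allylic alcohols, to the conjugated ketone and the enal, and leave the saturated ring carbinol, so the labile epoxy ketone is formed last under neutral heterogeneous conditions and both carbinol epimers converge on one product.

**Compound list**

1 | 2-methoxypropene | COC(C)=C | starting material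
2 | dichloroacetyl chloride | ClC(Cl)C(Cl)=O | starting material
3 | dichloroketene | ClC(Cl)=C=O | intermediate
4 | racemic 2,2-dichloro-3-methoxy-3-methylcyclobutan-1-one | COC1(C)CC(=O)C1(Cl)Cl | intermediate
5 | 3-methoxy-3-methylcyclobutan-1-one | COC1(C)CC(=O)C1 | intermediate
6 | 5-methylhexa-1,4-diene | CC(C)=CCC=C | starting material
7 | 3-methoxy-3,5,5-trimethyl-4-(prop-2-en-1-yl)cyclohexan-1-one (racemic, both diastereomers) | COC1(C)CC(=O)CC(C)(C)C1CC=C | intermediate
8 | racemic 3,5,5-trimethyl-4-(prop-2-en-1-yl)cyclohex-2-en-1-one | CC1=CC(=O)CC(C)(C)C1CC=C | intermediate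
9 | potassium 3,5,5-trimethyl-4-(prop-2-en-1-yl)cyclohexa-1,3-dien-1-olate | [K+].[O-]C1=CC(C)=C(CC=C)C(C)(C)C1 | intermediate
10 | 3,5,5-trimethyl-4-(prop-2-en-1-yl)cyclohex-3-en-1-one | CC1=C(CC=C)C(C)(C)CC(=O)C1 | intermediate
11 | (1S)-3,5,5-trimethyl-4-(prop-2-en-1-yl)cyclohex-3-en-1-ol | C=CCC1=C(C)C[C@H](O)CC1(C)C | intermediate
12 | (1R,3R,6S)-1,5,5-trimethyl-6-(prop-2-en-1-yl)-7-oxabicyclo[4.1.0]heptan-3-ol | C=CC[C@@]12O[C@]1(C)C[C@H](O)CC2(C)C | intermediate
13 | (1R,3S,6S)-1,5,5-trimethyl-6-(prop-2-en-1-yl)-7-oxabicyclo[4.1.0]heptan-3-yl benzoate | C=CC[C@@]12O[C@]1(C)C[C@@H](OC(=O)c3ccccc3)CC2(C)C | intermediate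
14 | ozonide (1,2,4-trioxolane) of 13 at the terminal alkene | C1OC(C[C@@]23O[C@]2(C)C[C@@H](OC(=O)c4ccccc4)CC3(C)C)OO1 | intermediate
15 | (1R,3S,6S)-1,5,5-trimethyl-6-(2-oxoethyl)-7-oxabicyclo[4.1.0]heptan-3-yl benzoate | O=CC[C@@]12O[C@]1(C)C[C@@H](OC(=O)c3ccccc3)CC2(C)C | intermediate
16 | 1-bromobut-2-yne | CC#CCBr | starting material
17 | diethyl but-2-yn-1-ylphosphonate | CC#CCP(=O)(OCC)OCC | intermediate
18 | (2E,4E,6E)-2,7-dimethylocta-2,4,6-trienedial | C\C(C=O)=C/C=C/C=C(C)/C=O | starting material
19 | sodium salt of the carbanion of 17 | [Na+].CC#C[CH-]P(=O)(OCC)OCC | intermediate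
20 | (2E,4E,6E,8E)-2,7-dimethyldodeca-2,4,6,8-tetraen-10-ynal | C\C(C=O)=C/C=C/C=C(C)/C=C/C#CC | intermediate
21 | (2E,4E,6E,8E)-2,7-dimethyldodeca-2,4,6,8-tetraen-10-yn-1-ol | C\C(CO)=C/C=C/C=C(C)/C=C/C#CC | intermediate
22 | alkenylzirconocene chloride of 21, zirconium on the methyl-bearing alkene carbon and on the alkoxide oxygen (cyclopentadienyl rings drawn sigma-bonded) | C\C(CO[Zr](Cl)(C1C=CC=C1)C1C=CC=C1)=C/C=C/C=C(C)/C=C/C=C(\C)[Zr](Cl)(C1C=CC=C1)C1C=CC=C1 | intermediate
23 | (2E,4E,6E,8E,10E)-11-iodo-2,7-dimethyldodeca-2,4,6,8,10-pentaen-1-ol | C\C(CO)=C/C=C/C=C(C)/C=C/C=C(\C)I | intermediate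
24 | (1R,3S,6S)-6-[(3E,5E,7E,9E,11E)-2,13-dihydroxy-3,7,12-trimethyltrideca-3,5,7,9,11-pentaen-1-yl]-1,5,5-trimethyl-7-oxabicyclo[4.1.0]heptan-3-yl benzoate (both carbinol epimers) | C\C(CO)=C/C=C/C=C(C)/C=C/C=C(\C)C(O)C[C@@]12O[C@]1(C)C[C@@H](OC(=O)c3ccccc3)CC2(C)C | intermediate
25 | (2E,4E,6E,8E,10E)-13-[(1S,4S,6R)-4-hydroxy-2,2,6-trimethyl-7-oxabicyclo[4.1.0]heptan-1-yl]-2,7,11-trimethyltrideca-2,4,6,8,10-pentaene-1,12-diol (both C12 epimers) | C\C(CO)=C/C=C/C=C(C)/C=C/C=C(\C)C(O)C[C@@]12O[C@]1(C)C[C@@H](O)CC2(C)C | intermediate
26 | (2E,4E,6E,8E,10E)-13-[(1S,4S,6R)-4-hydroxy-2,2,6-trimethyl-7-oxabicyclo[4.1.0]heptan-1-yl]-2,7,11-trimethyl-12-oxotrideca-2,4,6,8,10-pentaenal | C\C(C=O)=C/C=C/C=C(C)/C=C/C=C(\C)C(=O)C[C@@]12O[C@]1(C)C[C@@H](O)CC2(C)C | target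

**Summary**

Total step count: 15. Longest linear sequence: 11 steps (steps 1 to 8, then 13 to 15).

Steps most likely to fail:

Step 3 (proposed new method). The tertiary cation may lose a proton instead of closing the ring, the opened cyclobutanone may collapse to an acyclic enone before the alkene is captured, or the Lewis acid may oligomerise the diene. The fallback uses known vinylogous-ester chemistry and carries no numbered compound into it; it sets out from commercial 3-ethoxy-5,5-dimethylcyclohex-2-en-1-one and allyl bromide in place of 5 and 6, and comes back to the route at 8. The enol ether is deprotonated at the alpha'-carbon next to the gem-dimethyl group with LDA (THF, −78 °C) and allylated to give 3-ethoxy-5,5-dimethyl-6-(prop-2-en-1-yl)cyclohex-2-en-1-one F1. MeLi adds to the carbonyl to give 3-ethoxy-1,5,5-trimethyl-6-(prop-2-en-1-yl)cyclohex-2-en-1-ol F2, and aqueous HCl work-up (Stork–Danheiser transposition) hydrolyses the enol ether and dehydrates the carbinol to 8.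

Step 13. The slow chromium-mediated coupling may allow Lewis-acid opening of the tetrasubstituted epoxide, beta-elimination of the epoxy aldehyde, or erosion of alkene geometry. The fallback sets out from 23 and 15 and comes back at 24; it replaces the in situ chromium reagent by a preformed alkenyllithium at low temperature. 23 is silylated (TBSCl, imidazole, DMF) to tert-butyl{[(2E,4E,6E,8E,10E)-11-iodo-2,7-dimethyldodeca-2,4,6,8,10-pentaen-1-yl]oxy}dimethylsilane F3. Iodine–lithium exchange (t-BuLi, Et2O, −78 °C) gives the alkenyllithium F4, which is added at −78 °C to 15 to give the silyl ether of the adduct F5. TBAF buffered with AcOH (THF, 0 °C) then frees the primary alcohol and returns 24.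

Step 12. Zirconium may be placed with poor regiocontrol on the internal enyne, and the reagent may attack or isomerise the polyene. The fallback sets out from 18 (with commercial but-2-yn-1-ol) and comes back at 23; the iodide is installed on a four-carbon unit, where the alkoxide directs the metal, before the polyene is built. But-2-yn-1-ol is hydrozirconated (Cp2Zr(H)Cl, THF) and iodinated to (2E)-3-iodobut-2-en-1-ol F6. PBr3 gives (2E)-1-bromo-3-iodobut-2-ene F7, and P(OEt)3 gives diethyl [(2E)-3-iodobut-2-en-1-yl]phosphonate F8. Horner–Wadsworth–Emmons reaction of F8 (NaHMDS, THF, −78 °C) with excess 18 gives (2E,4E,6E,8E,10E)-11-iodo-2,7-dimethyldodeca-2,4,6,8,10-pentaenal F9, and NaBH4 reduction returns 23.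

Further compounds
F1 | step 3 | 3-ethoxy-5,5-dimethyl-6-(prop-2-en-1-yl)cyclohex-2-en-1-one | CCOC1=CC(=O)C(CC=C)C(C)(C)C1
F2 | step 3 | 3-ethoxy-1,5,5-trimethyl-6-(prop-2-en-1-yl)cyclohex-2-en-1-ol | CCOC1=CC(C)(O)C(CC=C)C(C)(C)C1
F3 | step 13 | tert-butyl{[(2E,4E,6E,8E,10E)-11-iodo-2,7-dimethyldodeca-2,4,6,8,10-pentaen-1-yl]oxy}dimethylsilane | C\C(CO[Si](C)(C)C(C)(C)C)=C/C=C/C=C(C)/C=C/C=C(\C)I
F4 | step 13 | alkenyllithium from F3 (lithium in place of iodine) | C\C(CO[Si](C)(C)C(C)(C)C)=C/C=C/C=C(C)/C=C/C=C(\C)[Li]
F5 | step 13 | 13-O-tert-butyldimethylsilyl ether of 24 | C\C(CO[Si](C)(C)C(C)(C)C)=C/C=C/C=C(C)/C=C/C=C(\C)C(O)C[C@@]12O[C@]1(C)C[C@@H](OC(=O)c3ccccc3)CC2(C)C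
F6 | step 12 | (2E)-3-iodobut-2-en-1-ol | C/C(I)=C\CO
F7 | step 12 | (2E)-1-bromo-3-iodobut-2-ene | C/C(I)=C\CBr
F8 | step 12 | diethyl [(2E)-3-iodobut-2-en-1-yl]phosphonate | C/C(I)=C\CP(=O)(OCC)OCC
F9 | step 12 | (2E,4E,6E,8E,10E)-11-iodo-2,7-dimethyldodeca-2,4,6,8,10-pentaenal | C\C(C=O)=C/C=C/C=C(C)/C=C/C=C(\C)I
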